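At early times the north-west run climbed to E 57 % by 3.00 h, then sank to 28 % by 15.0 h, so I took L to pass through X, D, E and G, each exchange costing one J.

| flask | L | J | remark | time |
|---|---|---|---|---|
| north-west | 0.50 M | 2.4 M | run made earlier |  |
| birch | 0.50 M | 0.500 M |  | 30 h |
| oak | 0.50 M | 1.50 M |  | 30 h |
| alder | 0.50 M | 0.750 M |  | 30 h |

north-west run (percent of the L charged)

| time / h | E / % |
|---|---|
| 1.00 | 48 |
| 3.00 | 57 |
| 5.00 | 52 |
| 8.00 | 44 |
| 12.0 | 34 |
| 15.0 | 28 |

(each reading ± 2 percentage points)

- what was read earlier has a scatter of 2 percentage points, one standard deviation
- no earlier run changes the charge of J; that part of a forecast is a guess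

1. which of these holds the largest part of the L at the end of birch (X / L / G / E / D)
2. which of these holds the largest part of the L at the end of oak (X / L / G / E / D)
3. which of these holds the largest part of the L at the end of alder (X / L / G / E / D)
4. E at the end of oak, in percent of the L charged

1. I folded the charges into one number for oak, 3.00: the equivalents of J, meaning J charged per L charged, which is the mean count of exchanges per L that the charge of J can pay for. Birch has 1.00, alder 1.50 and the north-west run 4.80.

2. I assumed that each step's rate follows the fraction of J left, which is a guess, as no earlier run changes J. On that guess a flask's mix follows the J used per L, not the hours.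

3. I expected J, the limiting reagent, to stop oak at a mean of 3.00 exchanges per L, which is the place of E, and birch at the place of X. Supposing that the north-west run passed that mean near its highest reading, I committed to about that reading, 57 % of E in oak, which itself carries a scatter of 2 percentage points.

4. One number gives a mean, not a spread. Alder's mean lies between X and D, so I chose X, weakly.

The forecast named X for birch, E for oak and D for alder, where it differs from me, and put E in oak at 65 % (50 % to 78 %), above my figure, saying “three exchanges per L, so E dominates”.

Oak ended with E at 58.3 %, and the equations were these.

    E ⇌ Z (K = 0.290, k = 0.380 /h)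
    L + J → Q + X (k = 2.20 /M/h)
    X + J → Q + D (k = 0.880 /M/h)
    D + J → Q + E (k = 9.70 /M/h)
    E + J → Q + G (k = 0.120 /M/h)

Beside E in oak stood Z at 16.9 %. Counting each form by its exchanges, with Z counted at the 3 exchanges of E, gives 2.99 per L at the end of oak, against 3.00 equivalents. The neighbour of oak charged with 0.30 M of L has 5.00 equivalents. It kept 25.7 % of its J, so it used 3.71 per L, and it ended with G at 71.3 %.

The earlier runs and the new flask come from a simulation on assumed constants; scatter was added.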